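## The problem

Numbering used throughout: C1 is the ketone carbon, C2=C3 the enone alkene (methyl on C3), C4 and C11 the cyclobutane CH carbons bonded to C3 and C1, C5 the cyclobutane CH bonded to the gem-dimethyl carbon C6, C7 and C9 the ester-bearing carbinols on either side of CH2 C8, and C10 the methyl-bearing quaternary cyclobutane carbon. In this numbering the target is (4R,5S,7R,9R,10R,11R).

The target is a cyclobutane (C4, C5, C11, C10) bridged across both diagonals. C4 and C11 carry the three-carbon enone unit C3–C2–C1 on one face, and C5 and C10 carry the four-carbon chain C6–C7–C8–C9 on the other, so a bicyclo[3.1.1]heptenone and a bicyclo[4.1.1]octane share the four-membered ring. The four cyclobutane stereocentres are locked relative to one another once both bridges exist, so only their absolute sense has to be set. C7 and C9 form an anti-1,3-diol flanked by the quaternary carbons C6 and C10. They lie in the local mirror plane of the core, far from the only element that breaks it (the direction of the enone), so they need reagent control. The sensitive groups are the enone (acidic C3 methyl, reducible carbonyl), the strained ring, and two neopentyl-type esters that must go on last. The enabling feature is that cutting C2=C3 leaves acetyl groups on C4 and C11 that are mirror images through the plane holding C5, C6, C7, C8, C9 and C10, provided C7 and C9 are at the ketone level. The core then hides a meso diketone, and one catalyst-controlled choice between two acetyl groups fixes C4, C5, C10 and C11 together. A constraint comes with it: C6 and C9 sit on the same face about 2.9 Å apart (model estimate). A quaternary C6 can occupy that position only if it is already tied to C9, and this fixes the order of the ring closures.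

## Retrosynthesis

**Esters and diol (20 ⇒ 19 ⇒ 18 ⇒ 17).** The two isovalerates are cut first, giving enone diol 19. The anti diol is traced to the 7,9-dione of trione 17 by a Corey–Bakshi–Shibata reduction. Both ring ketones have a quaternary carbon on one side and C8 on the other, so one catalyst enantiomer should give the same absolute sense at both, which is the anti diol. The enone carbonyl will be reduced as well, so triol 18 and a selective allylic re-oxidation to 19 are accepted in place of protecting-group steps.

**Enone ring (17 ⇒ 15), the key cut.** Cutting C2=C3 as an aldol condensation gives the meso bicyclic tetraketone 15, whose acetyl groups on C4 and C11 are enantiotopic. Cutting the seven-membered ring first was rejected. Closing the enone ring on the monocyclic diketone 11 would force its tert-alkyl arm and its ester into syn positions on a rigid bicyclo[3.1.1] frame. Together with the strain of the new bridge, this should make a reversible aldol closure uphill. In 15 the four-carbon bridge holds the two acetyl groups side by side, so the closure is pre-organised and relieves strain. The forward reaction must distinguish two enantiotopic methyl ketones; regiochemistry and relative configuration are not in question.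

**Unmasking and seven-membered ring (15 ⇒ 14 ⇒ 13 ⇒ 12 ⇒ 11).** The C8–C9 bond is cut as a Claisen condensation of a methyl ketone enolate onto the C10 ester, and the methyl ketone comes from a vinyl group by Wacker oxidation (13 from 12). A strong base cannot be used while the two ring acetyl groups are free: once the bridge pushes them together they would close the enone ring racemically. Ketals are excluded because two quaternary ketal carbons cannot sit in the syn positions of the bicycle. The acetyl groups are therefore carried from 11 as planar, non-acidic isopropenyl groups (12 to 14) and regenerated by neutral oxidative cleavage (14 to 15). The cost is two steps.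

**Cyclobutane (11 ⇒ 10 ⇒ 9).** The C5–C11 bond is cut by nitrogen deletion from pyrrolidine 9, which is one atom larger and can be made by cycloaddition. The acetyl-bearing carbons are epimerisable, so only the relation between the C5 arm and the C10 ester has to come out of the pyrrolidine correctly. The kinetic cyclobutane 10 is converted to the all-trans meso isomer 11 by base.

**Pyrrolidine (9 ⇒ 8 + 6; 8 ⇒ 7 + 3; 6 ⇒ 4 + 5; 3 ⇒ 2 ⇒ 1).** The C10–C11 and C4–C5 bonds are cut as an azomethine ylide [3+2] cycloaddition between aldimine 8 (from aminoacetone hydrochloride 7 and aldehyde 3) and keto-enoate 6. This places an acetyl group on each of the two carbons that need one and puts the ester and methyl on C10. The alternative pairing, with the ylide carrying C10, was rejected because its normal endo mode would place the ester trans to the arm. Keto-enoate 6 is a Wittig product of methyl pyruvate 4 and phosphorane 5; aldehyde 3 comes from acid 1 via alcohol 2.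

## Roads not taken

**Alternative 1:** This route cuts C5–C6 and C9–C10. A tertiary α-keto radical from bromo ynone A1 would add to C5 of the cyclohexane-fused methylbicyclobutane A2, and the resulting C10 radical would close onto the alkyne terminus to give tricyclic enone A3.
- Merits: it makes the hindered C5–C6 bond, the seven-membered ring and the cis C5/C10 relationship in one step, and it reaches the full carbon skeleton in fewer operations than the chosen plan.
- Weak points: A3 lacks the C9 oxygen, which would have to be introduced at a neopentyl β-carbon with reagent control. The enone ring must be rebuilt from a C3 ketal (methyl addition, C1 oxidation, C2=C3). The absolute configuration depends on an enantioenriched A2, for which no simple catalytic entry is evident, and the seven-membered radical closure competes with premature reduction.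
- Comparison: the chosen plan is longer to the tricycle, but at 17 every oxygen is in place at a usable oxidation level and chirality comes from a catalytic desymmetrisation of an achiral intermediate.

**Alternative 2:** This route cuts C4–C10. The titanocene chloride Cp2TiCl (trivalent titanium) would open the C9–C10 epoxide of the carvone-derived epoxy ketone A4 to a C10 radical that adds to the C4 carbonyl, giving cyclobutanol A5.
- Merits: the absolute configuration comes from the chiral pool, and C7 and C9 already carry oxygen with defined configuration. In that respect it is better than the late reagent-controlled reduction of the chosen plan.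
- Weak points: four-membered ring closure of a radical onto a ketone is reversible and needs efficient trapping. A5 carries a tertiary hydroxyl on C4 that would have to be replaced by hydrogen with retention at an allylic cyclobutane carbon, for which there is no reliable method. C1 still needs allylic oxidation, and A4 itself is a long synthesis.
- Comparison: the chosen plan carries C4–H from the start and needs no deoxygenation, at the price of setting C7 and C9 late.

**Alternative 3:** This route cuts C5–C11 and C4–C10. Tf2O and collidine would convert amide A6 into a keteniminium ion that adds across the nearer alkene of the diene in the crossed sense, giving the bridged cyclobutanone A7 after hydrolysis.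
- Merits: the cyclobutane and the seven-membered ring form in one step from an acyclic precursor, with a single carbinol stereocentre (C7) as the source of chirality. In ring construction this is clearly more economical than steps 4 to 9 here.
- Weak points: the crossed mode depends on an allyl cation that can also close at its far end (a six-membered ring) or in the fused sense. Induction from C7 through a flexible chain is uncertain. A7 still needs a one-carbon link between the C11 ketone and the isopropenyl group, and hydration of C8=C9 at the more hindered carbon anti to C7.
- Comparison: the chosen plan has a key step with only one possible ring-closure topology and an oxidation pattern that maps directly onto the target, against a longer route to its precursor.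

Key step: step 11

Assumption: the sense of enantiotopic-group selection by the cinchona amine on this bridged substrate cannot be assigned in advance; the pseudoenantiomer of the catalyst is chosen so that the product belongs to the drawn series.

## Route

Step 1
Reactants: 1 2,2-dimethylbut-3-enoic acid
Product: 2 2,2-dimethylbut-3-en-1-ol
Conditions: LiAlH4, Et2O, 0 °C to rt; aqueous work-up
Reagents that add atoms: none
Why: Hydride reduction of a carboxylic acid to the primary alcohol; the isolated vinyl group is inert and no stereocentre is involved.

Step 2
Reactants: 2 2,2-dimethylbut-3-en-1-ol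
Product: 3 2,2-dimethylbut-3-enal
Conditions: TEMPO (10 mol %), PhI(OAc)2, CH2Cl2, rt; distilled
Reagents that add atoms: none
Why: Oxoammonium (TEMPO) oxidation stops at the aldehyde; the aldehyde has no α-hydrogen, so it can neither enolise nor move the alkene into conjugation.

Step 3
Reactants: 4 methyl pyruvate; 5 1-(triphenylphosphoranylidene)propan-2-one
Product: 6 methyl (E)-2-methyl-4-oxopent-2-enoate
Conditions: CH2Cl2, rt to 40 °C
Reagents that add atoms: none
Why: Wittig olefination of the activated keto group by a stabilised ylide, which should place the acetyl group trans to the ester; any Z isomer is removed by chromatography.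

Step 4
Reactants: 7 aminoacetone hydrochloride; 3 2,2-dimethylbut-3-enal; 6 methyl (E)-2-methyl-4-oxopent-2-enoate
Product: 9 racemic methyl 2,4-diacetyl-3-methyl-5-(2-methylbut-3-en-2-yl)pyrrolidine-3-carboxylate having the 2-acetyl group and the 3-ester cis to the 5-alkyl group and the 4-acetyl group trans to it, via aldimine 8 (not isolated)
Conditions: 7, 3 (1.3 equiv), Et3N (1.05 equiv), 4 Å MS, CH2Cl2, 0 °C; then 6, AgOAc (10 mol %), Et3N (10 mol %), toluene, 0 °C to rt
Reagents that add atoms: none
Why: Condensation gives aldimine 8, whose silver-bound 2-azaallyl anion (chelated through N and the acetyl oxygen, W-shaped, hence 2,5-cis) undergoes the metal-catalysed azomethine ylide [3+2] cycloaddition with 6. The ketone of 6 should direct the nucleophilic ylide carbon to the methyl-bearing alkene carbon, since the reverse orientation would join the quaternary carbon to the neopentyl imine carbon. The dipolarophile is expected to turn its ester, not its acetyl group, toward silver because an acetyl group there would eclipse the tert-alkyl arm, so the E alkene puts the ester cis and the 4-acetyl trans to the arm.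

Step 5
Reactants: 9 the pyrrolidine of step 4
Product: 10 racemic methyl 2,4-diacetyl-1-methyl-3-(2-methylbut-3-en-2-yl)cyclobutane-1-carboxylate having the ester cis to the side chain and one acetyl group cis and the other trans to them
Conditions: N-(benzyloxy)-N-(pivaloyloxy)-4-(trifluoromethyl)benzamide (1.5 equiv), THF, 45 °C
Reagents that add atoms: none
Why: Nitrogen deletion: the amine attacks the anomeric amide, the adduct collapses to a 1,1-diazene, and loss of N2 leaves a short-lived singlet 1,4-diradical that recombines to the C5–C11 bond. Recombination should outrun bond rotation, so the arm stays cis to the ester; any scrambling at the acetyl-bearing carbon is corrected in step 6.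

Step 6
Reactants: 10 the kinetic cyclobutane of step 5
Product: 11 meso methyl 2,4-diacetyl-1-methyl-3-(2-methylbut-3-en-2-yl)cyclobutane-1-carboxylate having both acetyl groups cis to the 1-methyl group and trans to the side chain and the ester
Conditions: DBU (20 mol %), toluene, 40 °C
Reagents that add atoms: none
Why: Base-mediated epimerisation through the ring enolate moves the acetyl group that is cis to both the arm and the ester to the open face, giving the achiral all-trans isomer. The acetyl groups are now cis, but aldol closure would force the arm and the ester into syn positions, so it should not compete.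

Step 7
Reactants: 11 the meso diketone of step 6
Product: 12 meso methyl 1-methyl-3-(2-methylbut-3-en-2-yl)-2,4-di(prop-1-en-2-yl)cyclobutane-1-carboxylate with the ring configuration of 11
Conditions: Ph3PCH3Br, KOtBu, THF, 0 to 50 °C
Reagents that add atoms: methyltriphenylphosphonium bromide, C[P+](c1ccccc1)(c1ccccc1)c1ccccc1.[Br-]
Why: Wittig methylenation of both methyl ketones; the ester and the vinyl group are untouched. The isopropenyl groups are planar acetyl equivalents without acidic hydrogens, so they survive the base of step 9 and can lie side by side in the bicycle.

Step 8
Reactants: 12 the triene ester of step 7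
Product: 13 meso methyl 1-methyl-3-(2-methyl-3-oxobutan-2-yl)-2,4-di(prop-1-en-2-yl)cyclobutane-1-carboxylate
Conditions: PdCl2 (10 mol %), CuCl (cat.), O2 (1 atm), DMF–H2O, rt to 40 °C
Reagents that add atoms: water, O
Why: Wacker oxidation: hydroxypalladation of the monosubstituted vinyl group at its internal carbon gives the methyl ketone; the 1,1-disubstituted isopropenyl groups react much more slowly.

Step 9
Reactants: 13 the keto ester of step 8
Product: 14 meso 1,5,5-trimethyl-7,8-di(prop-1-en-2-yl)bicyclo[4.1.1]octane-2,4-dione with both isopropenyl groups anti to the four-carbon bridge
Conditions: KOtBu (3 equiv), THF, 0 to 50 °C; then 1 M HCl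
Reagents that add atoms: none
Why: Intramolecular Claisen (Dieckmann-type) condensation: the only enolate available, at the methyl group C8, acylates the C10 ester, which has no α-hydrogen, and the stabilised diketonate drives closure of the seven-membered ring. Only an ester cis to the arm can be reached, so ring closure also confirms the C5/C10 relationship.

Step 10
Reactants: 14 the bicyclic dione of step 9
Product: 15 meso 7,8-diacetyl-1,5,5-trimethylbicyclo[4.1.1]octane-2,4-dione with both acetyl groups anti to the four-carbon bridge and syn to each other
Conditions: OsO4 (5 mol %), NaIO4, 2,6-lutidine, dioxane–H2O, rt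
Reagents that add atoms: osmium tetroxide, O=[Os](=O)(=O)=O; sodium periodate, [Na+].[O-]I(=O)(=O)=O; water, O
Why: Lemieux–Johnson cleavage (dihydroxylation, then periodate cleavage) of both 1,1-disubstituted alkenes unveils the acetyl groups under buffered, near-neutral conditions that should not trigger an uncatalysed aldol. The hindered seven-membered 1,3-dione, mainly in its diketo form, should be left alone.

Step 11
Reactants: 15 the meso tetraketone of step 10
Product: 17 (4R,5S,10R,11R)-3,6,6,10-tetramethyl tricyclic enone-dione (longipin-2-ene-1,7,9-trione in the numbering above), via ketol 16 (not isolated)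
Conditions: 9-amino-9-deoxy-epi-quinidine or 9-amino-9-deoxy-epi-quinine (20 mol %, using the pseudoenantiomer that gives 17), AcOH (60 mol %), toluene, rt to 40 °C
Reagents that add atoms: none
Why: The primary amine condenses with one acetyl group; the iminium ion tautomerises to the enamine on its methyl side, whose terminal carbon (C2) adds to the carbonyl carbon (C3) of the other acetyl group. The ketol 16, bound as its iminium ion, then dehydrates and hydrolysis releases enone 17 and the catalyst. The closest known reaction type is the cinchona-primary-amine/acid-catalysed desymmetrising aldol condensation of 4-substituted heptane-2,6-diones to 5-substituted 3-methylcyclohex-2-enones; 15 is such a dione with C3 and C5 of the heptane chain tied together by C10. The six-membered ring closes in the 6-(enolexo)-exo-trig mode across the cyclobutane. No new tetrahedral centre survives dehydration, but C4, C5, C10 and C11 become stereogenic in this one event: their relative configuration is inherited from the bicycle, and their absolute configuration is set by the catalyst choosing the acetyl group on the R-configured ring carbon (the future C11) as the enamine donor. The only selectivity required is between the two enantiotopic acetyl groups. Regiochemistry is secured because each acetyl group can form a productive enamine only toward its methyl group, the two acetyl groups are held syn and about 3 Å apart, and the ring ketones are hindered and on the opposite face. Relief of the acetyl–acetyl repulsion and loss of water provide the driving force.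

Step 12
Reactants: 17 the tricyclic enone-dione of step 11
Product: 18 (4R,5S,7R,9R,10R,11R)-longipin-2-ene-1,7,9-triol as a mixture of C1 epimers
Conditions: (S)-2-methyl-CBS-oxazaborolidine (0.5 equiv), catecholborane (4 equiv), toluene, −40 to 0 °C; then MeOH, aqueous work-up
Reagents that add atoms: none
Why: Corey–Bakshi–Shibata reduction: at each ring ketone the quaternary neighbour (C6 or C10) is the large and C8 the small substituent, so the (S)-catalyst should deliver hydride to give the R carbinol at both C7 and C9, the anti diol. The enone carbonyl is reduced as well, with its configuration irrelevant; catecholborane is chosen because it does not hydroborate the C2=C3 alkene.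

Step 13
Reactants: 18 the triol of step 12
Product: 19 (4R,5S,7R,9R,10R,11R)-7,9-dihydroxylongipin-2-en-1-one
Conditions: MnO2 (activated, excess), CH2Cl2, rt
Reagents that add atoms: none
Why: MnO2 oxidises only the allylic C1 alcohol and restores the enone; the saturated, hindered carbinols at C7 and C9 are inert.

Step 14
Reactants: 19 the enone diol of step 13
Product: 20 (4R,5S,7R,9R,10R,11R)-7,9-bis(3-methylbutanoyloxy)longipin-2-en-1-one, the target
Conditions: isovaleryl chloride (4 equiv), pyridine, DMAP (cat.), CH2Cl2, 0 to 40 °C
Reagents that add atoms: isovaleryl chloride, CC(C)CC(Cl)=O
Why: DMAP-catalysed acylation of both hindered secondary alcohols with the acid chloride; no stereocentre is touched and the enone is stable to these conditions.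

## Compound list

1 | 2,2-dimethylbut-3-enoic acid | C=CC(C)(C)C(O)=O | starting material
2 | 2,2-dimethylbut-3-en-1-ol | C=CC(C)(C)CO | intermediate
3 | 2,2-dimethylbut-3-enal | C=CC(C)(C)C=O | intermediate
4 | methyl pyruvate | CC(=O)C(=O)OC | starting material
5 | 1-(triphenylphosphoranylidene)propan-2-one | CC(=O)C=P(c1ccccc1)(c1ccccc1)c1ccccc1 | starting material
6 | methyl (E)-2-methyl-4-oxopent-2-enoate | CC(=O)/C=C(\C)C(=O)OC | intermediate
7 | aminoacetone hydrochloride | CC(=O)CN.Cl | starting material
8 | (E)-1-[(2,2-dimethylbut-3-enylidene)amino]propan-2-one (aldimine, not isolated) | CC(=O)C/N=C/C(C)(C)C=C | intermediate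
9 | racemic pyrrolidine; 2-acetyl, 3-ester and 5-alkyl cis, 4-acetyl trans (one enantiomer drawn) | CC(=O)[C@H]1N[C@@H](C(C)(C)C=C)[C@H](C(C)=O)[C@@]1(C)C(=O)OC | intermediate
10 | racemic kinetic cyclobutane; ester cis to side chain, one acetyl cis and one trans to them (one enantiomer drawn) | CC(=O)[C@H]1[C@@H](C(C)(C)C=C)[C@H](C(C)=O)[C@@]1(C)C(=O)OC | intermediate
11 | meso all-trans methyl 2,4-diacetyl-1-methyl-3-(2-methylbut-3-en-2-yl)cyclobutane-1-carboxylate | CC(=O)[C@@H]1[C@@H](C(C)(C)C=C)[C@H](C(C)=O)[C@@]1(C)C(=O)OC | intermediate
12 | meso methyl 1-methyl-3-(2-methylbut-3-en-2-yl)-2,4-di(prop-1-en-2-yl)cyclobutane-1-carboxylate | C=C(C)[C@@H]1[C@@H](C(C)(C)C=C)[C@H](C(C)=C)[C@@]1(C)C(=O)OC | intermediate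
13 | meso methyl 1-methyl-3-(2-methyl-3-oxobutan-2-yl)-2,4-di(prop-1-en-2-yl)cyclobutane-1-carboxylate | C=C(C)[C@@H]1[C@@H](C(C)(C)C(C)=O)[C@H](C(C)=C)[C@@]1(C)C(=O)OC | intermediate
14 | meso 1,5,5-trimethyl-7,8-di(prop-1-en-2-yl)bicyclo[4.1.1]octane-2,4-dione | C=C(C)[C@@H]1[C@@H]2[C@H](C(C)=C)[C@@]1(C)C(=O)CC(=O)C2(C)C | intermediate
15 | meso 7,8-diacetyl-1,5,5-trimethylbicyclo[4.1.1]octane-2,4-dione | CC(=O)[C@@H]1[C@@H]2[C@H](C(C)=O)[C@@]1(C)C(=O)CC(=O)C2(C)C | intermediate
16 | tricyclic C3 ketol (either C3 epimer, not isolated) | CC1(O)CC(=O)[C@@H]2[C@@H]3[C@H]1[C@@]2(C)C(=O)CC(=O)C3(C)C | intermediate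
17 | (4R,5S,10R,11R)-longipin-2-ene-1,7,9-trione | CC1=CC(=O)[C@@H]2[C@@H]3[C@H]1[C@@]2(C)C(=O)CC(=O)C3(C)C | intermediate
18 | (4R,5S,7R,9R,10R,11R)-longipin-2-ene-1,7,9-triol, C1 epimers | CC1=CC(O)[C@@H]2[C@@H]3[C@H]1[C@@]2(C)[C@H](O)C[C@@H](O)C3(C)C | intermediate
19 | (4R,5S,7R,9R,10R,11R)-7,9-dihydroxylongipin-2-en-1-one | CC1=CC(=O)[C@@H]2[C@@H]3[C@H]1[C@@]2(C)[C@H](O)C[C@@H](O)C3(C)C | intermediate
20 | (4R,5S,7R,9R,10R,11R)-7,9-bis(3-methylbutanoyloxy)longipin-2-en-1-one | CC1=CC(=O)[C@@H]2[C@@H]3[C@H]1[C@@]2(C)[C@H](OC(=O)CC(C)C)C[C@@H](OC(=O)CC(C)C)C3(C)C | target

## Step count and least certain steps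

Total: 14 steps. Longest linear sequence: 13 steps (steps 1, 2 and 4 to 14; step 3 is a one-step branch).

**Step 11 (key step).** The most likely failure is insufficient discrimination between the two enantiotopic acetyl groups. An uncatalysed or acid-catalysed closure of the pre-organised diketone would make this worse, and the acidic 1,3-dione may tie up the basic catalyst. The fallback sets out from 15 and gives up the desymmetrisation in favour of a reagent-controlled separation. Closure with an achiral amine salt (pyrrolidine, AcOH) gives racemic trione, that is 17 together with its enantiomer, ent-trione F1. Reduction of the mixture as in step 12 converts 17 into 18 and F1 into the diastereomeric triol F2, which has the same 7R,9R carbinols on the mirror-image core. MnO2 oxidation as in step 13 gives 19 and the diastereomeric enone diol F3, which are separated by chromatography. The route is rejoined at 19, at the cost of half the material.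

**Step 4.** The most likely failure is the wrong orientation of the dipolarophile: the ketone rather than the ester under the metal. Sluggish or regiochemically reversed addition to the trisubstituted alkene is a related possibility. The wrong orientation would put the ester trans to the arm and give a C10 epimer that cannot be bridged. The fallback sets out from 6. Photochemical E-to-Z isomerisation gives methyl (Z)-2-methyl-4-oxopent-2-enoate F4, in which both carbonyl groups lie on the same side. The ordinary endo approach with 8 then gives the all-cis pyrrolidine F5, with the ester again cis to the arm. Nitrogen deletion as in step 5 gives the all-cis cyclobutane F6, and epimerisation of both acetyl-bearing carbons under the conditions of step 6 rejoins the route at 11.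

**Step 5.** The most likely failure is slow N–N bond formation at the doubly α-branched nitrogen. Fragmentation of the 1,4-diradical into two alkenes is a second risk, and a 1,2-vinyl shift at the arm-bearing radical is conceivable if recombination is slow. The fallback sets out from 9. Nitrosation with the small electrophile t-BuONO gives the N-nitrosopyrrolidine F7. Reduction with Na2S2O4 in aqueous NaOH/EtOH generates the 1,1-diazene directly, which loses N2; the route is rejoined at 10.

**Step 9.** The most likely failure is that the enolate does not reach the hindered ester in the all-axial conformer needed for bridging, leading to intermolecular condensation or recovered material. The fallback sets out from 12 and replaces the ester by a better electrophile. Reduction with i-Bu2AlH at −78 °C gives the aldehyde F8. Wacker oxidation as in step 8 gives the keto aldehyde F9. Intramolecular aldol addition (LiN(SiMe3)2, THF, −78 °C) gives the bicyclic ketol F10 as a mixture of C9 epimers, and Dess–Martin oxidation rejoins the route at 14.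

**Step 12.** The most likely failure is enolisation of the 1,3-dione by the borane. The resulting boron enolate would stop the reduction at the hydroxy ketone stage or erode selectivity at the second carbonyl. The fallback sets out from 17 and separates the two reductions. Stoichiometric (+)-DIP-Cl, the enantiomer that gives R carbinols from tert-alkyl ketones, should give the 9-hydroxy-7-ketone F11 and the 7-hydroxy-9-ketone F12. Hydroxyl-directed anti reduction of both with Me4NBH(OAc)3 (Evans–Saksena) leaves the enone untouched and rejoins the route at 19, bypassing 18 and step 13.

## Further compounds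

F1 | step 11 | ent-trione, (4S,5R,10S,11S)-longipin-2-ene-1,7,9-trione | CC1=CC(=O)[C@H]2[C@H]3[C@@H]1[C@]2(C)C(=O)CC(=O)C3(C)C
F2 | step 11 | diastereomeric triol, (4S,5R,7R,9R,10S,11S), C1 epimers | CC1=CC(O)[C@H]2[C@H]3[C@@H]1[C@]2(C)[C@H](O)C[C@@H](O)C3(C)C
F3 | step 11 | diastereomeric enone diol, (4S,5R,7R,9R,10S,11S) | CC1=CC(=O)[C@H]2[C@H]3[C@@H]1[C@]2(C)[C@H](O)C[C@@H](O)C3(C)C
F4 | step 4 | methyl (Z)-2-methyl-4-oxopent-2-enoate | CC(=O)/C=C(/C)C(=O)OC
F5 | step 4 | racemic all-cis pyrrolidine (both acetyl groups, ester and 5-alkyl group cis) | CC(=O)[C@H]1N[C@@H](C(C)(C)C=C)[C@@H](C(C)=O)[C@@]1(C)C(=O)OC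
F6 | step 4 | meso all-cis cyclobutane (both acetyl groups, ester and side chain cis) | CC(=O)[C@H]1[C@@H](C(C)(C)C=C)[C@@H](C(C)=O)[C@@]1(C)C(=O)OC
F7 | step 5 | racemic N-nitroso derivative of pyrrolidine 9 | CC(=O)[C@H]1N(N=O)[C@@H](C(C)(C)C=C)[C@H](C(C)=O)[C@@]1(C)C(=O)OC
F8 | step 9 | meso 1-methyl-3-(2-methylbut-3-en-2-yl)-2,4-di(prop-1-en-2-yl)cyclobutane-1-carbaldehyde | C=C(C)[C@@H]1[C@@H](C(C)(C)C=C)[C@H](C(C)=C)[C@@]1(C)C=O
F9 | step 9 | meso 1-methyl-3-(2-methyl-3-oxobutan-2-yl)-2,4-di(prop-1-en-2-yl)cyclobutane-1-carbaldehyde | C=C(C)[C@@H]1[C@@H](C(C)(C)C(C)=O)[C@H](C(C)=C)[C@@]1(C)C=O
F10 | step 9 | bicyclic ketol, 2-hydroxy-1,5,5-trimethyl-7,8-di(prop-1-en-2-yl)bicyclo[4.1.1]octan-4-one, C2 epimers | C=C(C)[C@@H]1[C@@H]2[C@H](C(C)=C)[C@@]1(C)C(O)CC(=O)C2(C)C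
F11 | step 12 | (4R,5S,9R,10R,11R)-9-hydroxylongipin-2-ene-1,7-dione | CC1=CC(=O)[C@@H]2[C@@H]3[C@H]1[C@@]2(C)[C@H](O)CC(=O)C3(C)C
F12 | step 12 | (4R,5S,7R,10R,11R)-7-hydroxylongipin-2-ene-1,9-dione | CC1=CC(=O)[C@@H]2[C@@H]3[C@H]1[C@@]2(C)C(=O)C[C@@H](O)C3(C)C
A1 | alternative 1 | 4-bromo-4-methylpent-1-yn-3-one | CC(C)(Br)C(=O)C#C
A2 | alternative 1 | cyclohexane-fused methylbicyclobutane with a dioxolane at C3 (central bond C5–C10) | C[C@]12[C@@H]3[C@H]1[C@H]2CCC31OCCO1
A3 | alternative 1 | tricyclic C7 enone with C3 ketal | O1CCOC13CC[C@@H]2[C@@H]4[C@H]3[C@@]2(C)C=CC(=O)C4(C)C
A4 | alternative 2 | cis-fused cyclohexenone–cycloheptane with C9–C10 epoxide and C7 silyl ether | CC1=CC[C@@H]2[C@H](C1=O)C(C)(C)[C@H](O[Si](C)(C)C(C)(C)C)C[C@H]3O[C@@]23C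
A5 | alternative 2 | tricyclic C4,C9-diol with C2=C3 alkene and C7 silyl ether | CC1=CC[C@@H]2[C@@H]3[C@@]1(O)[C@@]2(C)[C@H](O)C[C@@H](O[Si](C)(C)C(C)(C)C)C3(C)C
A6 | alternative 3 | (3Z,7E)-5-(tert-butyldimethylsilyloxy)-2,6,6,9-tetramethyl-1-(pyrrolidin-1-yl)deca-3,7,9-trien-1-one, C2 epimers | C=C(C)/C=C/C(C)(C)[C@H](O[Si](C)(C)C(C)(C)C)/C=C\C(C)C(=O)N1CCCC1
A7 | alternative 3 | bridged cyclobutanone with C4 isopropenyl and C7 silyl ether | C=C(C)[C@H]1[C@H]2C(=O)[C@]1(C)C=C[C@@H](O[Si](C)(C)C(C)(C)C)C2(C)C
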